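(The readings are simulated with made-up constants, noise included.)

| flask | starting material | remark | time |
|---|---|---|---|
| Sunday's | 0.0065 M | run made earlier |  |
| Friday's | 0.014 M | run made earlier |  |
| south | 0.012 M |  | 25 min |
| east | 0.023 M |  | 25 min |

- Sunday's (time / min: ring / %, open dimer / %): 2.50: 4.7, 1.3; 5.00: 10.5, 2.1; 8.00: 16.8, 3.7; 10.0: 20.0, 3.7; 12.0: 23.7, 5.1
- Friday's (time / min: ring / %, open dimer / %): 2.50: 4.3, 2.0; 5.00: 9.9, 6.2; 8.00: 14.5, 8.5; 10.0: 19.7, 7.0; 12.0: 21.7, 10.0

(scatter of a reading: 1 percentage point)

- the winner by share of ring in all that became ring or open dimer or open trimer; "neither" if no more than 2 percentage points parts them (south / east / neither)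
- share of ring in all that became ring or open dimer or open trimer, south
- share of ring in all that became ring or open dimer or open trimer, east

- in percentages every species weighs as the starting material in it: one open dimer counts as two
- in percentages every species weighs as the starting material in it: one open trimer counts as three
- steps that have been proposed: 2 starting material -> open dimer; starting material <-> dormant form; starting material -> ring; starting material + open dimer -> open trimer

Divide the open dimer by the ring at the last reading of each earlier run, then by the charge c of starting material: Sunday's gives 33.1 /M and Friday's 32.9 /M, so the ratio, read with the scatter of its readings, grows in step with c. We carry the mean, s = 33.0 /M, the percent of open dimer per percent of ring per molar of charge, a selectivity factor. If open dimer goes with the square of starting material and ring with its first power, and starting material falls exponentially, the ratio made so far is its starting value times the mean of one and f, the fraction of starting material remaining, which we take as the part of the charge read in neither ring nor open dimer, here 69.8% at 12.0 min as the mean of the two runs.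

Two versions of each flask can be solved in the head. If the ratio sc read at 12.0 min simply held to 25 min, the share of ring, one over one plus that ratio, would be 71.6% for south and 56.8% for east. If starting material were used to the end, sc would shrink by the factor one plus f, giving 81.1% and 69.1%. We place both flasks between these, taking for both the same exponential decay, which puts f at 47.2% by 25 min, below its value at 12.0 min. That multiplies sc by g = 0.867, and, setting aside the unread open trimer, we commit to 74.4% for south and 60.3% for east.

The forecast, resting on “ring formation is first order”, gives 75% for south, 63% for east, and south as winner; its figure for east stands above ours, though we name the same winner.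

The flasks give 74.6% for south and 61.2% for east, so south wins.

    2 starting material → open dimer (k = 0.00800 /M/s)
    starting material ⇌ dormant form (K = 1.10, k = 1.70 × 10⁻⁴ /s)
    starting material → ring (k = 3.90 × 10⁻⁴ /s)
    starting material + open dimer → open trimer (k = 0.00880 /M/s)

At 25.0 min east holds 2.96% open trimer, the species our reckoning set aside. For a flask like east but charged with 0.0092 M, s and g give a share of 79.2%, and that flask stands at 79.2%.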